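**Retrosynthetic overview**
- The chromene C3=C4 bond is made last but one, by DDQ dehydrogenation of a 2,2-dimethylchroman carried as its triacetate; acetate removal then gives the target.
- The pyranone (ring C) comes from a chalcone by 1,2-aryl shift with Tl(NO3)3, then acid closure onto the ring A oxygen unmasked from its MOM ether.
- The chalcone is made by Claisen–Schmidt aldol condensation of a ring A acetophenone with a ring B chroman aldehyde; this C–C bond becomes C2–C3 of the isoflavone.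
- Ring A acetophenone: from 2,5-dihydroxybenzaldehyde (Dakin-type oxidation, para-bromination, B-alkyl Suzuki for the side chain, ortho-lithiation/acetylation). Ring B aldehyde: from resorcinol and 3-methylbut-2-enoic acid.
- Ring order: dihydropyran of the ring B fragment first, pyranone second, chromene unsaturation last.

Assumption: the target has no stereocentre and no stereogenic double bond, so it is made as the one achiral compound drawn; intermediates with a transient stereocentre are racemic.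

**Step 1**
Reactants: 1 2,5-dihydroxybenzaldehyde
Product: 2 2,5-bis(benzyloxy)benzaldehyde
Conditions: BnBr (2.4 equiv), K2CO3 (3 equiv), DMF, 60 °C
Reagents that add atoms: benzyl bromide, BrCc1ccccc1
Why: Williamson ether synthesis alkylates both phenoxides, and the benzyl ethers survive every step up to the hydrogenolysis.

**Step 2**
Reactants: 2 2,5-bis(benzyloxy)benzaldehyde
Product: 4 2,5-bis(benzyloxy)phenol, via aryl formate 3 (not isolated)
Conditions: mCPBA (1.3 equiv), CH2Cl2, 0 °C → rt; then K2CO3 (cat.), MeOH, rt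
Reagents that add atoms: 3-chloroperoxybenzoic acid (mCPBA), OOC(=O)c1cccc(Cl)c1
Why: In this Baeyer–Villiger (Dakin-type) oxidation the electron-rich aryl group migrates to oxygen and the formate is methanolysed, so the third ring A oxygen arrives already differentiated from the two benzyl ethers.

**Step 3**
Reactants: 4 2,5-bis(benzyloxy)phenol
Product: 5 1,4-bis(benzyloxy)-2-(methoxymethoxy)benzene
Conditions: NaH (1.2 equiv), MOMCl (1.2 equiv), THF–DMF, 0 °C → rt
Reagents that add atoms: chloromethyl methyl ether (MOMCl), COCCl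
Why: O-alkylation of the phenoxide gives a MOM ether that directs ortho-lithiation, is base-stable and is later cleaved by mild acid without touching benzyl ethers.

**Step 4**
Reactants: 5 1,4-bis(benzyloxy)-2-(methoxymethoxy)benzene
Product: 6 1,4-bis(benzyloxy)-2-bromo-5-(methoxymethoxy)benzene
Conditions: NBS (1.05 equiv), MeCN, 0 °C, dark
Reagents that add atoms: N-bromosuccinimide, O=C1CCC(=O)N1Br
Why: Electrophilic aromatic bromination goes to the one position that is para to one alkoxy group and ortho to another (the 1,2,4-trialkoxybenzene pattern), which is where the side chain belongs.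

**Step 5**
Reactants: 6 1,4-bis(benzyloxy)-2-bromo-5-(methoxymethoxy)benzene; 7 2-methylbut-3-en-2-ol
Product: 9 4-[2,5-bis(benzyloxy)-4-(methoxymethoxy)phenyl]-2-methylbutan-2-ol, via alkylborane 8 (not isolated)
Conditions: 7 (1.6 equiv), 9-BBN (1.7 equiv), THF, 0 °C → rt; then 6, PdCl2(dppf) (5 mol %), aq. K3PO4, THF–DMF, 65 °C
Reagents that add atoms: none
Why: Anti-Markovnikov hydroboration of the terminal alkene followed by B-alkyl Suzuki–Miyaura coupling forms the aryl–CH2 bond and delivers the whole 3-hydroxy-3-methylbutyl chain without a reduction that could cleave benzyl ethers.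

**Step 6**
Reactants: 9 4-[2,5-bis(benzyloxy)-4-(methoxymethoxy)phenyl]-2-methylbutan-2-ol
Product: 11 1-[3,6-bis(benzyloxy)-5-(3-hydroxy-3-methylbutyl)-2-(methoxymethoxy)phenyl]ethan-1-one, via dilithio species 10 (not isolated)
Conditions: n-BuLi (2.5 equiv), THF, −20 → 0 °C; then MeC(O)N(OMe)Me (3 equiv), −78 → 0 °C; aq. NH4Cl
Reagents that add atoms: N-methoxy-N-methylacetamide, CC(=O)N(C)OC
Why: In this directed ortho-metalation the alkoxide forms first, lithiation then takes the only ring hydrogen flanked by two alkoxy groups (OMOM and OBn), and the Weinreb amide acylates the aryllithium without over-addition.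

**Step 7**
Reactants: 12 resorcinol; 13 3-methylbut-2-enoic acid
Product: 15 7-hydroxy-2,2-dimethylchroman-4-one, via acylresorcinol enone 14 (not isolated)
Conditions: P2O5–MeSO3H, 70 °C, 1 h
Reagents that add atoms: none
Why: Friedel–Crafts acylation of resorcinol at C4 followed by intramolecular oxa-Michael addition of the ortho hydroxyl closes the 2,2-dimethylchromanone.

**Step 8**
Reactants: 15 7-hydroxy-2,2-dimethylchroman-4-one
Product: 17 2,2-dimethylchroman-7-ol, via chroman-4-ol 16 (not isolated)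
Conditions: Et3SiH (3 equiv), CF3CO2H, rt → 50 °C
Reagents that add atoms: none
Why: In this ionic hydrogenation the protonated aryl ketone and then the benzylic cation from the carbinol, both stabilised by the para hydroxyl and the ortho ring oxygen, each accept hydride from Et3SiH to leave a methylene.

**Step 9**
Reactants: 17 2,2-dimethylchroman-7-ol
Product: 19 7-hydroxy-2,2-dimethylchroman-6-carbaldehyde, via salicyl alcohol 18 (not isolated)
Conditions: MgCl2 (1.5 equiv), Et3N, (CH2O)n (excess), MeCN, reflux; then 1 M HCl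
Reagents that add atoms: paraformaldehyde (as formaldehyde), C=O
Why: Magnesium-phenoxide-directed ortho-formylation (Casnati–Skattebøl) places the aldehyde at C6, the less hindered ortho position and also para to the ring oxygen, a second formaldehyde oxidising the hydroxymethyl intermediate.

**Step 10**
Reactants: 19 7-hydroxy-2,2-dimethylchroman-6-carbaldehyde
Product: 20 7-(benzyloxy)-2,2-dimethylchroman-6-carbaldehyde
Conditions: BnBr (1.3 equiv), K2CO3 (2 equiv), DMF, 60 °C
Reagents that add atoms: benzyl bromide, BrCc1ccccc1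
Why: Williamson ether synthesis masks the phenol, which as a phenoxide would deactivate the aldehyde in the aldol step and would interfere with the oxidative rearrangement.

**Step 11**
Reactants: 11 1-[3,6-bis(benzyloxy)-5-(3-hydroxy-3-methylbutyl)-2-(methoxymethoxy)phenyl]ethan-1-one; 20 7-(benzyloxy)-2,2-dimethylchroman-6-carbaldehyde
Product: 22 (E)-1-[3,6-bis(benzyloxy)-5-(3-hydroxy-3-methylbutyl)-2-(methoxymethoxy)phenyl]-3-[7-(benzyloxy)-2,2-dimethylchroman-6-yl]prop-2-en-1-one, via aldol adduct 21 (not isolated)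
Conditions: KOH (50% aq.), EtOH–THF, rt, 48 h
Reagents that add atoms: none
Why: In this Claisen–Schmidt crossed aldol condensation only the methyl ketone can enolise and only 20 is an aldehyde, and dehydration of the aldol gives the conjugated E-chalcone whose new C–C bond becomes C2–C3 of the isoflavone.

**Step 12**
Reactants: 22 the (E)-chalcone
Product: 23 1-[3,6-bis(benzyloxy)-5-(3-hydroxy-3-methylbutyl)-2-(methoxymethoxy)phenyl]-2-[7-(benzyloxy)-2,2-dimethylchroman-6-yl]-3,3-dimethoxypropan-1-one (racemic)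
Conditions: Tl(NO3)3·3H2O (1.2 equiv), MeOH–HC(OMe)3 (1:1), rt, 4 h
Reagents that add atoms: methanol, CO
Why: Oxythallation of the enone in methanol triggers an oxidative 1,2-aryl migration of the electron-rich ring B aryl from the β- to the α-carbon with loss of TlNO3, giving the β-keto acetal; its new stereocentre is racemic and is destroyed in the next step.

**Step 13**
Reactants: 23 the β-keto dimethyl acetal
Product: 25 5,8-bis(benzyloxy)-3-[7-(benzyloxy)-2,2-dimethylchroman-6-yl]-6-(3-hydroxy-3-methylbutyl)-4H-chromen-4-one, via free phenol acetal 24 (not isolated)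
Conditions: HCl (1 M in MeOH)–THF, 45 °C, 3 h
Reagents that add atoms: none
Why: Acid cleaves the MOM acetal and the freed ortho phenol adds to the oxocarbenium ion of the dimethyl acetal, loss of methanol giving the isoflavone by cyclodehydration; the regiochemistry is fixed because the other two ring A oxygens are still benzylated.

**Step 14**
Reactants: 25 the tribenzyl isoflavone
Product: 26 5,8-dihydroxy-3-(7-hydroxy-2,2-dimethylchroman-6-yl)-6-(3-hydroxy-3-methylbutyl)-4H-chromen-4-one
Conditions: H2 (1 atm), 10% Pd/C, EtOAc–MeOH, rt; monitored, used at once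
Reagents that add atoms: none
Why: Catalytic hydrogenolysis cleaves the three benzyl ethers while the tertiary alcohol, the saturated chroman and the chromone are retained.

**Step 15**
Reactants: 26 the trihydroxy chroman isoflavone
Product: 27 3-[7-(acetyloxy)-2,2-dimethylchroman-6-yl]-6-(3-hydroxy-3-methylbutyl)-4-oxo-4H-chromene-5,8-diyl diacetate
Conditions: Ac2O, pyridine, rt → 40 °C, Ar
Reagents that add atoms: acetic anhydride, CC(=O)OC(C)=O
Why: O-Acylation of the three phenols (the tertiary alcohol does not react without DMAP) protects the ring A hydroquinone from oxidation by DDQ.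

**Step 16**
Reactants: 27 the chroman triacetate
Product: 28 3-[7-(acetyloxy)-2,2-dimethyl-2H-chromen-6-yl]-6-(3-hydroxy-3-methylbutyl)-4-oxo-4H-chromene-5,8-diyl diacetate
Conditions: DDQ (2.2 equiv), dry 1,4-dioxane, reflux
Reagents that add atoms: none
Why: In this DDQ dehydrogenation, hydride abstraction from the benzylic C4 of the chroman, assisted by the ortho ring oxygen, and loss of a C3 proton give the 2,2-dimethyl-2H-chromene.

**Step 17**
Reactants: 28 the chromene triacetate
Product: 29 5,8-dihydroxy-6-(3-hydroxy-3-methylbutyl)-3-(7-hydroxy-2,2-dimethyl-2H-chromen-6-yl)-4H-chromen-4-one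
Conditions: K2CO3 (0.5 equiv), degassed MeOH, 0 °C → rt, Ar; then AcOH, aq. Na2S2O4 wash
Reagents that add atoms: none
Why: Base-catalysed transesterification (methanolysis) removes the three aryl acetates without affecting the chromene, the tertiary alcohol or the chromone, and air is excluded to keep the hydroquinone reduced.

**Compound list**
1 | 2,5-dihydroxybenzaldehyde | O=Cc1cc(O)ccc1O | starting material
2 | 2,5-bis(benzyloxy)benzaldehyde | O=Cc1cc(OCc2ccccc2)ccc1OCc1ccccc1 | intermediate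
3 | 2,5-bis(benzyloxy)phenyl formate (in situ) | O=COc1cc(OCc2ccccc2)ccc1OCc1ccccc1 | intermediate
4 | 2,5-bis(benzyloxy)phenol | Oc1cc(OCc2ccccc2)ccc1OCc1ccccc1 | intermediate
5 | 1,4-bis(benzyloxy)-2-(methoxymethoxy)benzene | COCOc1cc(OCc2ccccc2)ccc1OCc1ccccc1 | intermediate
6 | 1,4-bis(benzyloxy)-2-bromo-5-(methoxymethoxy)benzene | Brc1cc(OCc2ccccc2)c(OCOC)cc1OCc1ccccc1 | intermediate
7 | 2-methylbut-3-en-2-ol | CC(C)(O)C=C | starting material
8 | 4-(9-borabicyclo[3.3.1]nonan-9-yl)-2-methylbutan-2-ol (in situ) | CC(C)(O)CCB1C2CCCC1CCC2 | intermediate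
9 | 4-[2,5-bis(benzyloxy)-4-(methoxymethoxy)phenyl]-2-methylbutan-2-ol | CC(C)(O)CCc1cc(OCc2ccccc2)c(OCOC)cc1OCc1ccccc1 | intermediate
10 | lithium 4-[2,5-bis(benzyloxy)-3-lithio-4-(methoxymethoxy)phenyl]-2-methylbutan-2-olate (in situ) | [Li]OC(C)(C)CCc1cc(OCc2ccccc2)c(OCOC)c([Li])c1OCc1ccccc1 | intermediate
11 | 1-[3,6-bis(benzyloxy)-5-(3-hydroxy-3-methylbutyl)-2-(methoxymethoxy)phenyl]ethan-1-one | CC(=O)c1c(OCOC)c(OCc2ccccc2)cc(CCC(C)(C)O)c1OCc1ccccc1 | intermediate
12 | resorcinol (benzene-1,3-diol) | Oc1cccc(O)c1 | starting material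
13 | 3-methylbut-2-enoic acid | CC(C)=CC(=O)O | starting material
14 | 1-(2,4-dihydroxyphenyl)-3-methylbut-2-en-1-one (in situ) | CC(C)=CC(=O)c1ccc(O)cc1O | intermediate
15 | 7-hydroxy-2,2-dimethylchroman-4-one | CC1(C)CC(=O)c2ccc(O)cc2O1 | intermediate
16 | 2,2-dimethylchromane-4,7-diol (racemic, in situ) | CC1(C)CC(O)c2ccc(O)cc2O1 | intermediate
17 | 2,2-dimethylchroman-7-ol | CC1(C)CCc2ccc(O)cc2O1 | intermediate
18 | 6-(hydroxymethyl)-2,2-dimethylchroman-7-ol (in situ) | CC1(C)CCc2cc(CO)c(O)cc2O1 | intermediate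
19 | 7-hydroxy-2,2-dimethylchroman-6-carbaldehyde | CC1(C)CCc2cc(C=O)c(O)cc2O1 | intermediate
20 | 7-(benzyloxy)-2,2-dimethylchroman-6-carbaldehyde | CC1(C)CCc2cc(C=O)c(OCc3ccccc3)cc2O1 | intermediate
21 | 1-[3,6-bis(benzyloxy)-5-(3-hydroxy-3-methylbutyl)-2-(methoxymethoxy)phenyl]-3-[7-(benzyloxy)-2,2-dimethylchroman-6-yl]-3-hydroxypropan-1-one (racemic, in situ) | CC(C)(O)CCc1cc(OCc2ccccc2)c(OCOC)c(C(=O)CC(O)c2cc3c(cc2OCc2ccccc2)OC(C)(C)CC3)c1OCc1ccccc1 | intermediate
22 | (E)-1-[3,6-bis(benzyloxy)-5-(3-hydroxy-3-methylbutyl)-2-(methoxymethoxy)phenyl]-3-[7-(benzyloxy)-2,2-dimethylchroman-6-yl]prop-2-en-1-one | CC(C)(O)CCc1cc(OCc2ccccc2)c(OCOC)c(C(=O)/C=C/c2cc3c(cc2OCc2ccccc2)OC(C)(C)CC3)c1OCc1ccccc1 | intermediate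
23 | 1-[3,6-bis(benzyloxy)-5-(3-hydroxy-3-methylbutyl)-2-(methoxymethoxy)phenyl]-2-[7-(benzyloxy)-2,2-dimethylchroman-6-yl]-3,3-dimethoxypropan-1-one (racemic) | CC(C)(O)CCc1cc(OCc2ccccc2)c(OCOC)c(C(=O)C(C(OC)OC)c2cc3c(cc2OCc2ccccc2)OC(C)(C)CC3)c1OCc1ccccc1 | intermediate
24 | 1-[3,6-bis(benzyloxy)-2-hydroxy-5-(3-hydroxy-3-methylbutyl)phenyl]-2-[7-(benzyloxy)-2,2-dimethylchroman-6-yl]-3,3-dimethoxypropan-1-one (racemic, in situ) | CC(C)(O)CCc1cc(OCc2ccccc2)c(O)c(C(=O)C(C(OC)OC)c2cc3c(cc2OCc2ccccc2)OC(C)(C)CC3)c1OCc1ccccc1 | intermediate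
25 | 5,8-bis(benzyloxy)-3-[7-(benzyloxy)-2,2-dimethylchroman-6-yl]-6-(3-hydroxy-3-methylbutyl)-4H-chromen-4-one | CC(C)(O)CCc1cc(OCc2ccccc2)c2occ(-c3cc4c(cc3OCc3ccccc3)OC(C)(C)CC4)c(=O)c2c1OCc1ccccc1 | intermediate
26 | 5,8-dihydroxy-3-(7-hydroxy-2,2-dimethylchroman-6-yl)-6-(3-hydroxy-3-methylbutyl)-4H-chromen-4-one | CC(C)(O)CCc1cc(O)c2occ(-c3cc4c(cc3O)OC(C)(C)CC4)c(=O)c2c1O | intermediate
27 | 3-[7-(acetyloxy)-2,2-dimethylchroman-6-yl]-6-(3-hydroxy-3-methylbutyl)-4-oxo-4H-chromene-5,8-diyl diacetate | CC(C)(O)CCc1cc(OC(C)=O)c2occ(-c3cc4c(cc3OC(C)=O)OC(C)(C)CC4)c(=O)c2c1OC(C)=O | intermediate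
28 | 3-[7-(acetyloxy)-2,2-dimethyl-2H-chromen-6-yl]-6-(3-hydroxy-3-methylbutyl)-4-oxo-4H-chromene-5,8-diyl diacetate | CC(C)(O)CCc1cc(OC(C)=O)c2occ(-c3cc4c(cc3OC(C)=O)OC(C)(C)C=C4)c(=O)c2c1OC(C)=O | intermediate
29 | 5,8-dihydroxy-6-(3-hydroxy-3-methylbutyl)-3-(7-hydroxy-2,2-dimethyl-2H-chromen-6-yl)-4H-chromen-4-one (achiral) | CC(C)(O)CCc1cc(O)c2occ(-c3cc4c(cc3O)OC(C)(C)C=C4)c(=O)c2c1O | target

**Totals and weak points**
Total step count: 17. Longest linear sequence: 13 steps (steps 1–6, then 11–17); the ring B aldehyde is a 4-step branch (steps 7–10).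

Most likely to fail, first: step 6. Benzylic deprotonation of a benzyl ether (leading to Wittig rearrangement) or poor acylation of the hindered aryllithium could compete with the wanted ortho-lithiation. The fallback avoids organolithium chemistry, sets out from 9 and comes back at 11. Compound 9 is treated with 1 M HCl in MeOH to give 2,5-bis(benzyloxy)-4-(3-hydroxy-3-methylbutyl)phenol F1. Its single free ortho position is formylated with MgCl2, Et3N and paraformaldehyde to give 3,6-bis(benzyloxy)-2-hydroxy-5-(3-hydroxy-3-methylbutyl)benzaldehyde F2. The phenol is reprotected with MOMCl and i-Pr2NEt to give 3,6-bis(benzyloxy)-5-(3-hydroxy-3-methylbutyl)-2-(methoxymethoxy)benzaldehyde F3. MeMgBr (2.5 equiv) adds to the aldehyde to give racemic 4-[2,5-bis(benzyloxy)-3-(1-hydroxyethyl)-4-(methoxymethoxy)phenyl]-2-methylbutan-2-ol F4. Dess–Martin periodinane then oxidises the secondary benzylic alcohol to 11.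

Second: step 12. The very electron-rich rings may be attacked by Tl(NO3)3, or the aryl shift may be low-yielding. The fallback keeps the chalcone, sets out from 22 and comes back at 25. Weitz–Scheffer epoxidation (H2O2, NaOH, MeOH–THF) gives [3,6-bis(benzyloxy)-5-(3-hydroxy-3-methylbutyl)-2-(methoxymethoxy)phenyl]{trans-3-[7-(benzyloxy)-2,2-dimethylchroman-6-yl]oxiran-2-yl}methanone F5. BF3·OEt2 in CH2Cl2 at −20 °C opens the epoxide at the benzylic carbon and a 1,2-aroyl shift gives 3-[3,6-bis(benzyloxy)-5-(3-hydroxy-3-methylbutyl)-2-(methoxymethoxy)phenyl]-2-[7-(benzyloxy)-2,2-dimethylchroman-6-yl]-3-oxopropanal F6. Exposure to the HCl–MeOH conditions of step 13 removes the MOM group and cyclodehydrates this formyl ketone to 25.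

Third: step 16. The acetoxy group para to the ring fusion makes the chroman a poorer hydride donor, so the DDQ reaction may be slow or incomplete. The fallback sets out from 27 and comes back at 28. Radical benzylic bromination (NBS, cat. AIBN, PhCF3, 80 °C) at the electron-rich chroman C4 gives 3-[7-(acetyloxy)-4-bromo-2,2-dimethylchroman-6-yl]-6-(3-hydroxy-3-methylbutyl)-4-oxo-4H-chromene-5,8-diyl diacetate F7. Elimination with DBU in toluene then gives 28.

**Further compounds**
F1 | step 6 | 2,5-bis(benzyloxy)-4-(3-hydroxy-3-methylbutyl)phenol | CC(C)(O)CCc1cc(OCc2ccccc2)c(O)cc1OCc1ccccc1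
F2 | step 6 | 3,6-bis(benzyloxy)-2-hydroxy-5-(3-hydroxy-3-methylbutyl)benzaldehyde | O=Cc1c(O)c(OCc2ccccc2)cc(CCC(C)(C)O)c1OCc1ccccc1
F3 | step 6 | 3,6-bis(benzyloxy)-5-(3-hydroxy-3-methylbutyl)-2-(methoxymethoxy)benzaldehyde | O=Cc1c(OCOC)c(OCc2ccccc2)cc(CCC(C)(C)O)c1OCc1ccccc1
F4 | step 6 | 4-[2,5-bis(benzyloxy)-3-(1-hydroxyethyl)-4-(methoxymethoxy)phenyl]-2-methylbutan-2-ol (racemic) | CC(O)c1c(OCOC)c(OCc2ccccc2)cc(CCC(C)(C)O)c1OCc1ccccc1
F5 | step 12 | [3,6-bis(benzyloxy)-5-(3-hydroxy-3-methylbutyl)-2-(methoxymethoxy)phenyl]{trans-3-[7-(benzyloxy)-2,2-dimethylchroman-6-yl]oxiran-2-yl}methanone (racemic, one enantiomer drawn) | CC(C)(O)CCc1cc(OCc2ccccc2)c(OCOC)c(C(=O)[C@@H]2O[C@H]2c2cc3c(cc2OCc2ccccc2)OC(C)(C)CC3)c1OCc1ccccc1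
F6 | step 12 | 3-[3,6-bis(benzyloxy)-5-(3-hydroxy-3-methylbutyl)-2-(methoxymethoxy)phenyl]-2-[7-(benzyloxy)-2,2-dimethylchroman-6-yl]-3-oxopropanal (racemic, enolisable) | CC(C)(O)CCc1cc(OCc2ccccc2)c(OCOC)c(C(=O)C(C=O)c2cc3c(cc2OCc2ccccc2)OC(C)(C)CC3)c1OCc1ccccc1
F7 | step 16 | 3-[7-(acetyloxy)-4-bromo-2,2-dimethylchroman-6-yl]-6-(3-hydroxy-3-methylbutyl)-4-oxo-4H-chromene-5,8-diyl diacetate (racemic) | CC(C)(O)CCc1cc(OC(C)=O)c2occ(-c3cc4c(cc3OC(C)=O)OC(C)(C)CC4Br)c(=O)c2c1OC(C)=O
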